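**Retrosynthetic overview**
- Daphnodorin C comes from its penta-O-benzyl ether. The benzofuranone ring is cut by an aryne annulation of a tertiary α-hydroxy ester with 3,5-bis(benzyloxy)benzyne: O–aryl bond first, then acyl substitution at the ester.
- The dihydrofuran ring and the later spiro carbon come from a one-flask union of an 8-bromo-7-fluoroflavan with the C3 linchpin ArCH(OH)–CO–CO2Et. C8–Li adds to the ketone (C8–C bond), then the carbinol oxygen displaces fluoride at C7 (O–C7 bond).
- Enabling feature: in flavan ring A, C8 lies between C7 and C8a (which bears pyran O1), and C7 is meta to both ring-A oxygens (on C5 and C8a). A C7–F/C8–Li pair is therefore a storable 1,2-dipole: F and O1 flank the carbanion, and the meta oxygens do not switch off SNAr at C7. The O–CH(Ar)–C(=O) triad of the upper half is its match.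
- Stereochemistry: flavan C2 is set by asymmetric transfer hydrogenation and CH(Ar) by a catalytic asymmetric diazoester aldol. The spiro carbon is relayed from CH(Ar) by Cram chelation (aryl cis to the spiro oxygen).
- Ring order: pyran ring of the flavan (SNAr), then the dihydrofuran ring, then the benzofuranone ring.

Key step: step 8

The ProPhenol/Bu2Mg catalyst enantiomer that gives the (S)-carbinol in the diazoester aldol is assigned by a test reaction; both ligand antipodes are equally available.

Step 1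
Reactants: 1 4-bromo-3,5-difluorophenol
Product: 2 3-bromo-2,4-difluoro-6-hydroxybenzaldehyde
Conditions: MgCl2, Et3N, (CH2O)n, MeCN, reflux; then 1 M HCl
Reagents that add atoms: paraformaldehyde (as formaldehyde) C=O
Why: Casnati–Skattebøl ortho-formylation, in which the magnesium phenolate delivers formaldehyde only ortho to oxygen, the two ortho positions of 1 are equivalent by symmetry, and a second formaldehyde oxidises the benzylic alkoxide to the aldehyde.

Step 2
Reactants: 2 3-bromo-2,4-difluoro-6-hydroxybenzaldehyde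
Product: 3 6-(benzyloxy)-3-bromo-2,4-difluorobenzaldehyde
Conditions: BnBr, K2CO3, DMF, rt
Reagents that add atoms: benzyl bromide BrCc1ccccc1
Why: Williamson ether synthesis on the only acidic OH, with a carbonate base too weak and too poorly nucleophilic to attack the C–F bonds.

Step 3
Reactants: 3 6-(benzyloxy)-3-bromo-2,4-difluorobenzaldehyde; 4 1-[4-(benzyloxy)phenyl]ethanone
Product: 5 (E)-3-[6-(benzyloxy)-3-bromo-2,4-difluorophenyl]-1-[4-(benzyloxy)phenyl]prop-2-en-1-one
Conditions: aq NaOH, cat. Bu4NBr, THF, 0 °C → rt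
Reagents that add atoms: none
Why: Claisen–Schmidt condensation of a non-enolisable aldehyde with a methyl ketone, giving the (E)-enone by E1cB dehydration, run without alcohol solvent so that no alkoxide can displace the aldehyde-activated fluorides.

Step 4
Reactants: 5 (E)-3-[6-(benzyloxy)-3-bromo-2,4-difluorophenyl]-1-[4-(benzyloxy)phenyl]prop-2-en-1-one
Product: 7 (1S)-3-[6-(benzyloxy)-3-bromo-2,4-difluorophenyl]-1-[4-(benzyloxy)phenyl]propan-1-ol, via the saturated ketone 3-[6-(benzyloxy)-3-bromo-2,4-difluorophenyl]-1-[4-(benzyloxy)phenyl]propan-1-one 6 (not isolated)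
Conditions: RuCl[(S,S)-TsDPEN](p-cymene) (cat.), HCO2H–Et3N 5:2, DMF, 40 °C
Reagents that add atoms: none
Why: Noyori–Ikariya asymmetric transfer hydrogenation used as a domino 1,4- then 1,2-reduction of a chalcone, in which the (S,S)-catalyst delivers hydride to the aryl ketone through the CH/π-organised transition state to set the (S)-carbinol, and benzyl ethers, C–Br and C–F are inert.

Step 5
Reactants: 7 (1S)-3-[6-(benzyloxy)-3-bromo-2,4-difluorophenyl]-1-[4-(benzyloxy)phenyl]propan-1-ol
Product: 8 (2S)-5-(benzyloxy)-2-[4-(benzyloxy)phenyl]-8-bromo-7-fluorochromane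
Conditions: NaH, DMF, 0 → 60 °C
Reagents that add atoms: none
Why: intramolecular SNAr etherification (6-exo) at the only fluoride within reach, which is activated by the ortho bromine and the meta fluorine, and because the carbinol C–O bond is not broken the (S) configuration is retained as flavan C2.

Step 6
Reactants: 9 4-(benzyloxy)benzaldehyde; 10 ethyl diazoacetate
Product: 11 ethyl (3S)-3-[4-(benzyloxy)phenyl]-2-diazo-3-hydroxypropanoate
Conditions: ProPhenol (cat.; whichever enantiomer delivers the (3S) product), Bu2Mg (cat.), cis-cyclopentane-1,2-diol (cat.), THF, −20 °C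
Reagents that add atoms: none
Why: dinuclear magnesium–ProPhenol-catalysed direct asymmetric aldol addition of the diazoester C–H to an aromatic aldehyde, in which the chiral pocket selects one aldehyde face and sets the only catalytically made stereocentre of the upper half.

Step 7
Reactants: 11 ethyl (3S)-3-[4-(benzyloxy)phenyl]-2-diazo-3-hydroxypropanoate
Product: 12 ethyl (3S)-3-[4-(benzyloxy)phenyl]-3-hydroxy-2-oxopropanoate
Conditions: DMDO (dried acetone solution), CH2Cl2, −20 → 0 °C; evaporate, toluene azeotrope, use at once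
Reagents that add atoms: dimethyldioxirane CC1(C)OO1
Why: dioxirane oxidation of an α-diazo ester to the α-keto ester by oxygen transfer with loss of N2, under neutral conditions with only volatile by-products, so that the base-labile carbinol stereocentre should be kept.

Step 8
Reactants: 8 (2S)-5-(benzyloxy)-2-[4-(benzyloxy)phenyl]-8-bromo-7-fluorochromane; 12 ethyl (3S)-3-[4-(benzyloxy)phenyl]-3-hydroxy-2-oxopropanoate
Product: 16 ethyl (2S,8S,9S)-5-(benzyloxy)-2,8-bis[4-(benzyloxy)phenyl]-9-hydroxy-3,4,8,9-tetrahydro-2H-furo[2,3-h]chromene-9-carboxylate, via the lithium alkoxide of the keto ester 13 (not isolated), via the 7-fluorochroman-8-yllithium 14 (not isolated), via the dilithium dialkoxide adduct 15 (not isolated)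
Conditions: 12, LDA (1.0 equiv), THF, −78 °C; separately 8, n-BuLi, THF, −78 °C; combine at −78 °C; then t-BuOK, DMPU, −78 → 50 °C; pH 7 buffer
Reagents that add atoms: none
Why: Br/Li exchange gives 14, whose C8 carbanion is flanked by C7–F and by the pyran oxygen on C8a and keeps LiF at −78 °C; it adds to the ketone of 13 (organolithium 1,2-addition to an α-keto ester under Cram chelate control), and after Li/K exchange the secondary alkoxide of 15 displaces fluoride at C7 (intramolecular SNAr etherification, the known route from 2-(2-fluoroaryl)ethanols to 2,3-dihydrobenzofurans). The only ring closed, the dihydrofuran ring, forms by 5-exo attack of oxygen at the ipso carbon C7 followed by loss of fluoride. The new quaternary stereocentre (the later spiro carbon) is controlled by the carbinol centre of 12: lithium ties alkoxide O and ketone O into a five-membered chelate and 14 enters from the face bearing H, which after ring closure places the tertiary oxygen cis and the ester trans to the 4-(benzyloxy)phenyl group as in the target, while the carbinol C–O bond is never broken and that centre is retained. Ketone-over-ester selectivity rests on the higher electrophilicity of the chelated α-keto carbonyl, and addition should outrun enolisation because 13 is already anionic and the addition is run at −78 °C. Site selectivity of the second event is structural: one C–F bond is left, the secondary alkoxide closes a five-membered ring whereas the tertiary one could only close a four-membered ring, and C7 is meta to the oxygens on C5 and C8a, so they do not load the Meisenheimer positions. No β-alkoxy ketone is ever present, so retro-aldol cleavage is closed, and the ester keeps the tertiary benzylic alcohol of 16 from ionising.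

Step 9
Reactants: 17 3,5-bis(benzyloxy)phenol
Product: 18 3,5-bis(benzyloxy)-2-bromophenol
Conditions: NBS (1.0 equiv), CH2Cl2, −78 → 0 °C
Reagents that add atoms: N-bromosuccinimide O=C1CCC(=O)N1Br
Why: electrophilic aromatic bromination directed ortho to the free OH, the two ortho positions being equivalent and the para position being shielded between two benzyloxy groups.

Step 10
Reactants: 18 3,5-bis(benzyloxy)-2-bromophenol
Product: 21 3,5-bis(benzyloxy)-2-(trimethylsilyl)phenyl trifluoromethanesulfonate, via the aryl trimethylsilyl ether 19 (not isolated), via the lithium 2-(trimethylsilyl)phenolate 20 (not isolated)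
Conditions: HMDS, THF, 65 °C, evaporate; n-BuLi, THF, −78 °C; Tf2O, −78 → 0 °C
Reagents that add atoms: hexamethyldisilazane C[Si](C)(C)N[Si](C)(C)C; trifluoromethanesulfonic anhydride O=S(=O)(OS(=O)(=O)C(F)(F)F)C(F)(F)F
Why: standard o-silylaryl triflate synthesis by O-silylation, Br/Li exchange, retro-Brook O→C silyl migration and triflation of the released phenolate.

Step 11
Reactants: 16 ethyl (2S,8S,9S)-5-(benzyloxy)-2,8-bis[4-(benzyloxy)phenyl]-9-hydroxy-3,4,8,9-tetrahydro-2H-furo[2,3-h]chromene-9-carboxylate; 21 3,5-bis(benzyloxy)-2-(trimethylsilyl)phenyl trifluoromethanesulfonate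
Product: 24 penta-O-benzyldaphnodorin C, (2S,2'S,8'S)-4,5',6-tris(benzyloxy)-2',8'-bis[4-(benzyloxy)phenyl]-3',4'-dihydro-2'H,3H,8'H-spiro[1-benzofuran-2,9'-furo[2,3-h]chromen]-3-one, via the potassium alkoxide of the hydroxy ester 22 (not isolated), via 3,5-bis(benzyloxy)benzyne 23 (not isolated)
Conditions: KH, THF, 0 °C; then 21 (2 equiv), CsF, 18-crown-6, THF, 0 → 40 °C
Reagents that add atoms: none
Why: Proposed new method: fluoride releases aryne 23, whose triple bond is polarised by the adjacent benzyloxy group so that the tertiary alkoxide 22 attacks the distal carbon, and the aryl anion formed next to that benzyloxy group closes the benzofuranone ring by 5-exo-trig acyl substitution at the neighbouring ethyl ester with loss of ethoxide, no stereocentre being touched; the closest known reaction types are the aryne annulations of methyl salicylates to xanthones and of α-amino esters to indolin-3-ones.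

Step 12
Reactants: 24 penta-O-benzyldaphnodorin C
Product: 25 daphnodorin C, (2S,2'S,8'S)-4,5',6-trihydroxy-2',8'-bis(4-hydroxyphenyl)-3',4'-dihydro-2'H,3H,8'H-spiro[1-benzofuran-2,9'-furo[2,3-h]chromen]-3-one
Conditions: H2 (1 atm), Pd(OH)2/C, THF–MeOH, rt
Reagents that add atoms: none
Why: catalytic hydrogenolysis of five aryl benzyl ethers under neutral conditions, as in flavan-3-ol syntheses, where the exocyclic O–CH2Ph bonds are cleaved faster than the ring benzylic C–O bonds and no stereocentre is affected.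

**Compound list**
1 | 4-bromo-3,5-difluorophenol | Oc1cc(F)c(Br)c(F)c1 | starting material
2 | 3-bromo-2,4-difluoro-6-hydroxybenzaldehyde | O=Cc1c(O)cc(F)c(Br)c1F | intermediate
3 | 6-(benzyloxy)-3-bromo-2,4-difluorobenzaldehyde | O=Cc1c(OCc2ccccc2)cc(F)c(Br)c1F | intermediate
4 | 1-[4-(benzyloxy)phenyl]ethanone | CC(=O)c1ccc(OCc2ccccc2)cc1 | starting material
5 | (E)-3-[6-(benzyloxy)-3-bromo-2,4-difluorophenyl]-1-[4-(benzyloxy)phenyl]prop-2-en-1-one | O=C(/C=C/c1c(OCc2ccccc2)cc(F)c(Br)c1F)c1ccc(OCc2ccccc2)cc1 | intermediate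
6 | 3-[6-(benzyloxy)-3-bromo-2,4-difluorophenyl]-1-[4-(benzyloxy)phenyl]propan-1-one | O=C(CCc1c(OCc2ccccc2)cc(F)c(Br)c1F)c1ccc(OCc2ccccc2)cc1 | intermediate
7 | (1S)-3-[6-(benzyloxy)-3-bromo-2,4-difluorophenyl]-1-[4-(benzyloxy)phenyl]propan-1-ol | O[C@H](c1ccc(OCc2ccccc2)cc1)CCc1c(OCc2ccccc2)cc(F)c(Br)c1F | intermediate
8 | (2S)-5-(benzyloxy)-2-[4-(benzyloxy)phenyl]-8-bromo-7-fluorochromane | Brc1c(F)cc(OCc2ccccc2)c2c1O[C@H](c1ccc(OCc3ccccc3)cc1)CC2 | intermediate
9 | 4-(benzyloxy)benzaldehyde | O=Cc1ccc(OCc2ccccc2)cc1 | starting material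
10 | ethyl diazoacetate | CCOC(=O)C=[N+]=[N-] | starting material
11 | ethyl (3S)-3-[4-(benzyloxy)phenyl]-2-diazo-3-hydroxypropanoate | O[C@H](C(=[N+]=[N-])C(=O)OCC)c1ccc(OCc2ccccc2)cc1 | intermediate
12 | ethyl (3S)-3-[4-(benzyloxy)phenyl]-3-hydroxy-2-oxopropanoate | O[C@H](C(=O)C(=O)OCC)c1ccc(OCc2ccccc2)cc1 | intermediate
13 | lithium alkoxide of 12 | [Li]O[C@H](C(=O)C(=O)OCC)c1ccc(OCc2ccccc2)cc1 | intermediate
14 | (2S)-5-(benzyloxy)-2-[4-(benzyloxy)phenyl]-7-fluorochroman-8-yllithium | [Li]c1c(F)cc(OCc2ccccc2)c2c1O[C@H](c1ccc(OCc3ccccc3)cc1)CC2 | intermediate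
15 | dilithium dialkoxide of ethyl (2S,3S)-2-{(2S)-5-(benzyloxy)-2-[4-(benzyloxy)phenyl]-7-fluorochroman-8-yl}-3-[4-(benzyloxy)phenyl]-2,3-dihydroxypropanoate | CCOC(=O)[C@](O[Li])(c1c(F)cc(OCc2ccccc2)c2c1O[C@H](c1ccc(OCc3ccccc3)cc1)CC2)[C@@H](O[Li])c1ccc(OCc2ccccc2)cc1 | intermediate
16 | ethyl (2S,8S,9S)-5-(benzyloxy)-2,8-bis[4-(benzyloxy)phenyl]-9-hydroxy-3,4,8,9-tetrahydro-2H-furo[2,3-h]chromene-9-carboxylate | CCOC(=O)[C@]1(O)c2c(cc(OCc3ccccc3)c4c2O[C@H](c2ccc(OCc5ccccc5)cc2)CC4)O[C@H]1c1ccc(OCc2ccccc2)cc1 | intermediate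
17 | 3,5-bis(benzyloxy)phenol | Oc1cc(OCc2ccccc2)cc(OCc2ccccc2)c1 | starting material
18 | 3,5-bis(benzyloxy)-2-bromophenol | Oc1cc(OCc2ccccc2)cc(OCc2ccccc2)c1Br | intermediate
19 | [3,5-bis(benzyloxy)-2-bromophenoxy]trimethylsilane | C[Si](C)(C)Oc1cc(OCc2ccccc2)cc(OCc2ccccc2)c1Br | intermediate
20 | lithium 3,5-bis(benzyloxy)-2-(trimethylsilyl)phenolate | [Li]Oc1cc(OCc2ccccc2)cc(OCc2ccccc2)c1[Si](C)(C)C | intermediate
21 | 3,5-bis(benzyloxy)-2-(trimethylsilyl)phenyl trifluoromethanesulfonate | C[Si](C)(C)c1c(OS(=O)(=O)C(F)(F)F)cc(OCc2ccccc2)cc1OCc1ccccc1 | intermediate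
22 | potassium alkoxide of 16 | CCOC(=O)[C@]1(O[K])c2c(cc(OCc3ccccc3)c4c2O[C@H](c2ccc(OCc5ccccc5)cc2)CC4)O[C@H]1c1ccc(OCc2ccccc2)cc1 | intermediate
23 | 3,5-bis(benzyloxy)benzyne | C1#CC(OCc2ccccc2)=CC(OCc2ccccc2)=C1 | intermediate
24 | penta-O-benzyldaphnodorin C | O=C1c2c(OCc3ccccc3)cc(OCc3ccccc3)cc2O[C@]12c1c(cc(OCc3ccccc3)c3c1O[C@H](c1ccc(OCc4ccccc4)cc1)CC3)O[C@H]2c1ccc(OCc2ccccc2)cc1 | intermediate
25 | daphnodorin C | O=C1c2c(O)cc(O)cc2O[C@]12c1c(cc(O)c3c1O[C@H](c1ccc(O)cc1)CC3)O[C@H]2c1ccc(O)cc1 | target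

Total step count: 12. Longest linear sequence: 8 (steps 1–5, 8, 11, 12).

**Steps most likely to fail**

1. Step 11.
   - What may go wrong: O-arylation of the crowded tertiary alkoxide may lose out to capture of the aryne by fluoride or by the ethoxide that is released. The aryl anion may also be protonated before it reaches the ester.
   - Fallback (known chemistry, sets out from 16 and returns at 24): DIBAL-H in CH2Cl2 at −78 °C reduces the ester to the α-hydroxy aldehyde F1. Commercial 5-fluororesorcinol is dibenzylated to 1,3-bis(benzyloxy)-5-fluorobenzene F2. NBS brominates it para to one benzyloxy group to give 1,5-bis(benzyloxy)-2-bromo-3-fluorobenzene F3, and n-BuLi at −78 °C exchanges the bromide to give 2,4-bis(benzyloxy)-6-fluorophenyllithium F4. This reagent adds to F1 to give the 1,2-diol F5 (epimers at the new carbinol, of no consequence). MnO2 or Dess–Martin oxidation gives the α-hydroxy 2-fluoroaryl ketone F6. K2CO3 in DMF then closes the benzofuranone ring by carbonyl-activated intramolecular SNAr of the tertiary alkoxide.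

2. Step 8.
   - What may go wrong: the aryllithium may lose LiF, the keto ester may enolise and lose configurational integrity before addition, chelate control may erode, or the fluoride displacement may be slow enough for the dialkoxide to decompose.
   - Fallback (sets out from 8, with 9 and 10 for the antipodal linchpin, and returns at 16; it builds the ether from the phenol side with inversion): 2-(trimethylsilyl)ethanol/KHMDS in THF–DMF displaces the bromine-activated fluoride of 8 to give the 7-[2-(trimethylsilyl)ethoxy]-8-bromoflavan F7. The antipodal ProPhenol catalyst turns 9 and 10 into the (3R)-diazo aldol F8. TBSCl/imidazole gives its silyl ether F9, and DMDO gives the (3R)-silyloxy keto ester F10. n-BuLi converts F7 into the aryllithium F11, which adds to F10 at −78 °C under polar Felkin–Anh control (no chelation through the bulky silyl ether) to give the (2S,3R)-adduct F12. TBAF removes both silicon groups to give the phenol diol F13. DIAD/PPh3 then closes the dihydrofuran ring by intramolecular Mitsunobu etherification, with inversion at the carbinol carbon.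

3. Step 12.
   - What may go wrong: the two ring benzylic C–O bonds may be over-hydrogenolysed, or the spiro C–O bond may ionise on the catalyst support with aromatisation to the benzofuran.
   - Fallback (sets out from 24 and returns at 25): non-reductive debenzylation with BCl3 and pentamethylbenzene as cation scavenger in CH2Cl2 at −78 °C, quenched cold with MeOH. This fallback makes no new compound (F0).

**Further compounds**
F1 | step 11 | (2S,8S,9S)-5-(benzyloxy)-2,8-bis[4-(benzyloxy)phenyl]-9-hydroxy-3,4,8,9-tetrahydro-2H-furo[2,3-h]chromene-9-carbaldehyde | O=C[C@]1(O)c2c(cc(OCc3ccccc3)c4c2O[C@H](c2ccc(OCc5ccccc5)cc2)CC4)O[C@H]1c1ccc(OCc2ccccc2)cc1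
F2 | step 11 | 1,3-bis(benzyloxy)-5-fluorobenzene | Fc1cc(OCc2ccccc2)cc(OCc2ccccc2)c1
F3 | step 11 | 1,5-bis(benzyloxy)-2-bromo-3-fluorobenzene | Brc1c(F)cc(OCc2ccccc2)cc1OCc1ccccc1
F4 | step 11 | 2,4-bis(benzyloxy)-6-fluorophenyllithium | [Li]c1c(F)cc(OCc2ccccc2)cc1OCc1ccccc1
F5 | step 11 | [2,4-bis(benzyloxy)-6-fluorophenyl]{(2S,8S,9R)-5-(benzyloxy)-2,8-bis[4-(benzyloxy)phenyl]-9-hydroxy-3,4,8,9-tetrahydro-2H-furo[2,3-h]chromen-9-yl}methanol | OC(c1c(F)cc(OCc2ccccc2)cc1OCc1ccccc1)[C@]1(O)c2c(cc(OCc3ccccc3)c4c2O[C@H](c2ccc(OCc5ccccc5)cc2)CC4)O[C@H]1c1ccc(OCc2ccccc2)cc1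
F6 | step 11 | [2,4-bis(benzyloxy)-6-fluorophenyl]{(2S,8S,9S)-5-(benzyloxy)-2,8-bis[4-(benzyloxy)phenyl]-9-hydroxy-3,4,8,9-tetrahydro-2H-furo[2,3-h]chromen-9-yl}methanone | O=C(c1c(F)cc(OCc2ccccc2)cc1OCc1ccccc1)[C@]1(O)c2c(cc(OCc3ccccc3)c4c2O[C@H](c2ccc(OCc5ccccc5)cc2)CC4)O[C@H]1c1ccc(OCc2ccccc2)cc1
F7 | step 8 | (2S)-5-(benzyloxy)-2-[4-(benzyloxy)phenyl]-8-bromo-7-[2-(trimethylsilyl)ethoxy]chromane | Brc1c(OCC[Si](C)(C)C)cc(OCc2ccccc2)c2c1O[C@H](c1ccc(OCc3ccccc3)cc1)CC2
F8 | step 8 | ethyl (3R)-3-[4-(benzyloxy)phenyl]-2-diazo-3-hydroxypropanoate | O[C@@H](C(=[N+]=[N-])C(=O)OCC)c1ccc(OCc2ccccc2)cc1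
F9 | step 8 | ethyl (3R)-3-[4-(benzyloxy)phenyl]-3-[(tert-butyldimethylsilyl)oxy]-2-diazopropanoate | CC(C)(C)[Si](C)(C)O[C@@H](C(=[N+]=[N-])C(=O)OCC)c1ccc(OCc2ccccc2)cc1
F10 | step 8 | ethyl (3R)-3-[4-(benzyloxy)phenyl]-3-[(tert-butyldimethylsilyl)oxy]-2-oxopropanoate | CC(C)(C)[Si](C)(C)O[C@@H](C(=O)C(=O)OCC)c1ccc(OCc2ccccc2)cc1
F11 | step 8 | (2S)-5-(benzyloxy)-2-[4-(benzyloxy)phenyl]-7-[2-(trimethylsilyl)ethoxy]chroman-8-yllithium | [Li]c1c(OCC[Si](C)(C)C)cc(OCc2ccccc2)c2c1O[C@H](c1ccc(OCc3ccccc3)cc1)CC2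
F12 | step 8 | ethyl (2S,3R)-2-{(2S)-5-(benzyloxy)-2-[4-(benzyloxy)phenyl]-7-[2-(trimethylsilyl)ethoxy]chroman-8-yl}-3-[4-(benzyloxy)phenyl]-3-[(tert-butyldimethylsilyl)oxy]-2-hydroxypropanoate | CCOC(=O)[C@](O)(c1c(OCC[Si](C)(C)C)cc(OCc2ccccc2)c2c1O[C@H](c1ccc(OCc3ccccc3)cc1)CC2)[C@H](O[Si](C)(C)C(C)(C)C)c1ccc(OCc2ccccc2)cc1
F13 | step 8 | ethyl (2S,3R)-2-{(2S)-5-(benzyloxy)-2-[4-(benzyloxy)phenyl]-7-hydroxychroman-8-yl}-3-[4-(benzyloxy)phenyl]-2,3-dihydroxypropanoate | CCOC(=O)[C@](O)(c1c(O)cc(OCc2ccccc2)c2c1O[C@H](c1ccc(OCc3ccccc3)cc1)CC2)[C@H](O)c1ccc(OCc2ccccc2)cc1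
F0 | step 12 | none | none
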